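## The problem

Compound 19 is a 2,2-dimethyl-2H-chromene whose benzene ring (ring A) carries three different oxygen functions in a phloroglucinol pattern: the pyran oxygen O1 at C8a, a free hydroxyl at C5 and a methoxyl at C7. The acyl side chain sits at C6, between the last two. A synthesis must therefore tell three formerly equivalent oxygens apart and place the acyl group at C6 and not at C8, the other free and equally activated position. The side chain is a β-hydroxy ketone (C1' carbonyl, C2' methylene, C3' carbinol bearing phenyl) and holds the only stereocentre, (S) at C3'. That centre lies three bonds from ring A, nothing in the bicycle can control it, and it is best bought and carried through. The β-hydroxy ketone is fragile: base cleaves it by retro-aldol reaction, and acid or base dehydrates it to a chalcone that the C5 hydroxyl can close to a flavanone, destroying the stereocentre. The C3=C4 double bond is an electron-rich styrene that tolerates neither strong Lewis or protic acids, electrophilic halogen nor hydrogenation, which excludes classical Friedel–Crafts acylation and benzyl protection. The enabling feature is that the C5 hydroxyl and the C6 acyl carbon are ortho neighbours, the pair an aryne delivers when it inserts into the acyl C–O bond of a carboxylic acid. The C7 methoxyl next to C6 can polarise a C5–C6 aryne so that oxygen goes to C5 and carbon to C6.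

## Retrosynthesis

**19 from 18.** The last cut is the O–CH2 bond of a methoxymethyl ether on the C3' oxygen. Protection is needed because a free C3' hydroxyl would compete with the carboxylate for the aryne and would leave the product open to retro-aldol cleavage under hot fluoride. A silyl ether would not survive fluoride at high temperature, a benzyl ether could only be removed by hydrogenolysis that also saturates C3=C4, and an ester at C3' would be eliminated from the β-acyloxy ketone. The acetal is inert to fluoride and base. Compound 18 differs from 19 only in this group; the forward step must exchange the acetal without touching the chromene or dehydrating the β-hydroxy ketone.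

**18 from 13 and 16.** The C5–O and C6–C1' bonds are cut together. Read backwards, the 2-hydroxyaryl ketone arises by insertion of the 5,6-aryne 17 into the acyl C–O bond of acid 16, and 17 comes from the ortho-silylaryl triflate 13 and fluoride. The neighbouring cuts are weaker:
- Friedel–Crafts or Fries acylation of chromenol 6 needs Lewis acids that attack the chromene and the acetal, and would divide between C6 and C8.
- Aryllithium acylation at C6 needs the C5 oxygen protected and an enolisable β-alkoxy acyl donor; it is kept only as a reserve.

The aryne cut makes both bonds at the crowded C5/C6 edge in one operation without strong base or Lewis acid. It divides the target into a chromene half without stereochemistry and a small acid that holds the only stereocentre. The forward reaction must send the carboxylate oxygen to C5 and not C6, must let the C6 anion capture the acyl group faster than a proton, and must pass C3' and its acetal through unchanged.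

**16 from 15 and 14.** The ester C–O bond and the acetal O–CH2 bond are cut, leading to the hydroxy ester 14, which is sold as the single (S) enantiomer. Creating C3' by an asymmetric aldol reaction on a 6-acetylchromene would build the stereocentre beside a chelating phenol ketone; buying it avoids that entirely. The forward steps only have to avoid β-elimination of the C3' oxygen.

**13 from 6 by way of 7 and 11.** The C6–Si bond and the S–O bond are cut, and the C5 oxygen is traced back through an N-isopropylcarbamate to the free phenol 6. The carbamate directs lithiation to C6, the only position ortho to it and also flanked by the C7 methoxyl, through the N-silyl species 8, 9 and 10. Base-induced loss of the carbamate then gives the silyl phenol 12, which is triflated in the same flask. The alternative of ortho-bromination followed by a silyl shift exposes the electron-rich alkene and C8 to electrophilic bromine and is held in reserve. The forward sequence must keep the organolithium away from C8 and from the C3=C4 bond.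

**6 from 4, 3, 1 and 2.** The C3=C4 bond is traced back to the C4 ketone of chromanone 4 through diol 5. The C7 O–CH3 bond is cut to give diol 3, and the C4–C4a and O1–C2 bonds are cut to give phloroglucinol 1 and 3-methylbut-2-enoic acid 2. A ring in which one oxygen is already methylated would offer two kinds of free ring positions, and an annulation or formylation would have to choose between them; electrophiles favour the position para to a hydroxyl, not the one between the hydroxyls. The symmetric triol 1 can give only one chromanone, and in 3 the C4 carbonyl ties up the C5 hydroxyl in a hydrogen bond, so methylation goes to C7 alone. The forward steps need a reduction and dehydration that spare the free phenol.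

## Roads not taken

**Alternative 1:** The cut removes the pyran ring. O1–C8a, C4–C4a and O1–C2 are broken, leading to the aryne precursor 5-methoxy-3-(methoxymethoxy)-2-(trimethylsilyl)phenyl trifluoromethanesulfonate A2 and 3-methylbut-2-enal A3. In the forward sense fluoride releases a 3-alkoxyaryne that adds across the aldehyde C=O of A3. The resulting benzoxete opens to an ortho-quinone methide, and 6π-electrocyclisation gives 7-methoxy-5-(methoxymethoxy)-2,2-dimethyl-2H-chromene A1.
- Merits: the chromene is assembled in one operation, and the alkoxy group steers oxygen to the correct aryne carbon.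
- Weak points: A2 has to be made from 5-methoxyresorcinol A4 by telling its two equivalent hydroxyls apart, a statistical mono-protection. Arynes also undergo ene reactions with enals, and the carbonyl addition normally needs a large excess of aldehyde. Above all, A1 still lacks the side chain, so the C6 acylation must follow by ortho-lithiation and reaction with an enolisable β-alkoxy acyl donor.
- Comparison: this road is at least as good in two respects. Its organolithium and fluoride steps run on a simple benzene rather than a chromene, and the β-alkoxy ketone never meets fluoride at 125 °C. The chosen plan sets against this that its aryne step makes the two bonds at the hindered C5/C6 edge, which Alternative 1 leaves to three further steps, and that its ring A regiochemistry rests on symmetry and chelation. The two roads meet in the reserve for step 9, which passes through the same compound as A1.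

**Alternative 2:** Ring A is cut at C5–C6 and C7–C8. This gives the diene 5-[methoxy(trimethylsilyloxy)methylidene]-2,2-dimethyl-6-methylidene-5,6-dihydro-2H-pyran A6 and the push-pull ynone (S)-5-(tert-butyldimethylsilyloxy)-1-methoxy-5-phenylpent-1-yn-3-one A7. A Diels–Alder reaction joins the nucleophilic methylidene terminus to the methoxy-bearing alkyne carbon and the ketene acetal carbon to the acyl-bearing one. Loss of methanol and of the silyl group aromatises the adduct to (S)-3-(tert-butyldimethylsilyloxy)-1-(5-hydroxy-7-methoxy-2,2-dimethyl-2H-chromen-6-yl)-3-phenylpropan-1-one A5.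
- Merits: all substituents of ring A arrive in one step with polarity-matched regiochemistry, the side chain is already attached, the phenol emerges free, and A5 is one deprotection from 19. In convergence and in avoiding any differentiation of phloroglucinol oxygens it is better than the chosen plan.
- Weak points: A6 derives from a monocyclic 2H-pyran ester, a class that equilibrates with open dienones, and as a cross-conjugated triene it should polymerise readily. A7 is a sensitive alkoxy ynone that must be made by acylating a methoxyacetylide with a chiral β-silyloxy acyl donor. The aromatisation must lose methanol from C5 and not the silyloxy group. There is no close precedent for this diene.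
- Comparison: the chosen plan sets shelf-stable partners 13 and 16 and a known insertion reaction against a benzannulation whose two components are both unknown and labile.

**Alternative 3:** The two C2–CH3 bonds are cut, leading to 5-hydroxy-7-methoxy-2H-chromen-2-one A8. Excess methyllithium adds twice to the lactone carbonyl, and acid recloses O1–C2 to give 7-methoxy-2,2-dimethyl-2H-chromen-5-ol A9, which is the same compound as 6.
- Merits: this is a known way to gem-dimethylchromenes and reaches the chromenol in two steps from a coumarin.
- Weak points: A8 has to come from A4 by a Pechmann-type condensation that can also close on the other side and give the 7-hydroxy-5-methoxy isomer. The free phenoxide deactivates the lactone and consumes reagent, and conjugate addition competes. The key step forms none of the bonds that make 19 difficult, so the C5–O/C6–acyl pair remains unsolved.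
- Comparison: as a front end it is one step shorter than steps 1 to 3 and could feed into steps 4 to 10 unchanged if A8 were obtained isomerically pure. The chosen plan sets against it the unambiguous regiochemistry of the route from 1. As a strategy for the whole molecule it would have to fall back on acylation of 6, which is unselective between C6 and C8.

Key step: step 9

Remark: 14 is taken as the commercial (S) enantiomer and its C3' centre is carried through unchanged; diol 5 is racemic at C4, which is of no consequence because that centre is removed in the same step.

## Route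

Step 1
Reactants: 1 phloroglucinol (benzene-1,3,5-triol); 2 3-methylbut-2-enoic acid
Product: 3 5,7-dihydroxy-2,2-dimethylchroman-4-one
Conditions: MeSO3H, P2O5, 70 °C
Reagents that add atoms: none
Why: Friedel–Crafts acylation of the triol by activated 2, followed by intramolecular oxa-Michael addition of an ortho hydroxyl to the β,β-dimethyl enone, closes the pyranone; the threefold symmetry of 1 allows only one chromanone.

Step 2
Reactants: 3 5,7-dihydroxy-2,2-dimethylchroman-4-one
Product: 4 5-hydroxy-7-methoxy-2,2-dimethylchroman-4-one
Conditions: MeI (1.05 equiv), K2CO3 (1.0 equiv), acetone, rt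
Reagents that add atoms: iodomethane, CI
Why: Williamson etherification; the C5 hydroxyl is hydrogen-bonded to the C4 carbonyl and is much less acidic and nucleophilic, so one equivalent of base and iodomethane should alkylate the C7 hydroxyl alone.

Step 3
Reactants: 4 5-hydroxy-7-methoxy-2,2-dimethylchroman-4-one
Product: 6 7-methoxy-2,2-dimethyl-2H-chromen-5-ol, via chromane-4,5-diol 5 (not isolated)
Conditions: NaBH4, THF/MeOH, 0 °C to rt; aq. NH4Cl work-up; then p-TsOH·H2O (cat.), toluene, 50 °C
Reagents that add atoms: none
Why: Borohydride reduction of the aryl ketone gives benzylic alcohol 5, and acid-catalysed E1 dehydration through the oxygen-stabilised benzylic cation gives the C3=C4 double bond; this is the standard chromanone-to-chromene sequence.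

Step 4
Reactants: 6 7-methoxy-2,2-dimethyl-2H-chromen-5-ol
Product: 7 7-methoxy-2,2-dimethyl-2H-chromen-5-yl N-isopropylcarbamate
Conditions: i-PrNCO, Et3N (cat.), CH2Cl2, rt
Reagents that add atoms: isopropyl isocyanate, CC(C)N=C=O
Why: Amine-catalysed addition of the phenol to the isocyanate (carbamoylation) installs the directing group for ortho-metalation; no other nucleophile is present.

Step 5
Reactants: 7 7-methoxy-2,2-dimethyl-2H-chromen-5-yl N-isopropylcarbamate
Product: 11 7-methoxy-2,2-dimethyl-6-(trimethylsilyl)-2H-chromen-5-yl N-isopropylcarbamate, via N-silyl carbamate 8 (not isolated), via 6-lithio N-silyl carbamate 9 (not isolated), via N-silyl 6-trimethylsilyl carbamate 10 (not isolated)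
Conditions: TBSOTf, TMEDA, Et2O, 0 °C to rt; n-BuLi, TMEDA, −78 °C; TMSCl, −78 °C to rt; aq. NaHSO4
Reagents that add atoms: chlorotrimethylsilane, C[Si](C)(C)Cl; tert-butyldimethylsilyl trifluoromethanesulfonate, CC(C)(C)[Si](C)(C)OS(=O)(=O)C(F)(F)F, and n-butyllithium, [Li]CCCC (their atoms remain only in the intermediates 8 to 10)
Why: Directed ortho-metalation: the N–H is masked in the flask as 8, n-BuLi/TMEDA removes the C6 proton (the only one ortho to the carbamate, and also flanked by the C7 methoxyl) to give 9, and silylation gives 10; the acidic work-up cleaves only the N–Si bond.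

Step 6
Reactants: 11 7-methoxy-2,2-dimethyl-6-(trimethylsilyl)-2H-chromen-5-yl N-isopropylcarbamate
Product: 13 7-methoxy-2,2-dimethyl-6-(trimethylsilyl)-2H-chromen-5-yl trifluoromethanesulfonate, via 6-silyl chromen-5-ol 12 (not isolated)
Conditions: Et2NH, DBU, MeCN, 40 °C; then PhNTf2, rt
Reagents that add atoms: N-phenylbis(trifluoromethanesulfonimide), O=S(=O)(N(c1ccccc1)S(=O)(=O)C(F)(F)F)C(F)(F)F
Why: DBU deprotonates the carbamate N–H and triggers E1cB loss of isopropyl isocyanate, which Et2NH traps as a urea; the phenoxide of 12 is triflated in the same flask, the usual one-pot route to ortho-silylaryl triflates that avoids isolating the silyl phenol.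

Step 7
Reactants: 14 ethyl (S)-3-hydroxy-3-phenylpropanoate
Product: 15 ethyl (S)-3-(methoxymethoxy)-3-phenylpropanoate
Conditions: MOMCl, i-Pr2NEt, CH2Cl2, 0 °C to rt
Reagents that add atoms: chloromethyl methyl ether, COCCl
Why: O-Alkylation of the secondary alcohol with the chloromethyl ether and a hindered amine base (acetal formation); no bond at C3' is broken, so the (S) configuration is retained, and the weak base should not provoke β-elimination.

Step 8
Reactants: 15 ethyl (S)-3-(methoxymethoxy)-3-phenylpropanoate
Product: 16 (S)-3-(methoxymethoxy)-3-phenylpropanoic acid
Conditions: LiOH, THF/H2O, 0 °C to rt; then 1 M HCl to pH 3 at 0 °C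
Reagents that add atoms: lithium hydroxide, [Li+].[OH-] (its oxygen ends in the carboxyl group)
Why: Saponification of the ethyl ester with hydroxide at low temperature; the acetal is stable to base and to the brief cold acidification, and C3' is not involved.

Step 9
Reactants: 13 7-methoxy-2,2-dimethyl-6-(trimethylsilyl)-2H-chromen-5-yl trifluoromethanesulfonate; 16 (S)-3-(methoxymethoxy)-3-phenylpropanoic acid
Product: 18 (S)-1-(5-hydroxy-7-methoxy-2,2-dimethyl-2H-chromen-6-yl)-3-(methoxymethoxy)-3-phenylpropan-1-one, via 5,6-aryne 17 (not isolated)
Conditions: CsF (4 equiv), THF, 125 °C, sealed tube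
Reagents that add atoms: none
Why: Fluoride attacks silicon in 13 and the C6 carbanion expels triflate from C5 to give aryne 17, while CsF converts 16 into its caesium carboxylate. The carboxylate oxygen adds to C5, the aryne carbon remote from the C7 methoxyl, because the inductive pull of that oxygen distorts the aryne and stabilises the negative charge developing at C6. The C6 aryl anion then attacks the ester carbonyl on the neighbouring oxygen through a four-membered alkoxide, which reopens by C–O cleavage to the aryl ketone and the C5 phenoxide, so the aryne has formally inserted into the acyl C–O bond and C5–O and C6–C1' are the two new bonds. The closest known reaction is the fluoride-induced insertion of arynes into the C–O bond of carboxylic acids, which gives 2-hydroxyaryl ketones in hot THF. No ring is closed (the four-membered ring is only transient) and no stereocentre is formed; C3' lies β to the reacting carboxyl, is not acidic, and should keep its (S) configuration. Three selectivities are needed: regiochemistry, secured by the C7 methoxyl as in 3-alkoxyarynes; acyl transfer in preference to protonation of the C6 anion (which would stop at the aryl ester), secured by the high temperature and the aprotic medium; and survival of the β-acetal, secured by its inertness to fluoride and by the product being a phenoxide whose further deprotonation at C2' is disfavoured.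

Step 10
Reactants: 18 (S)-1-(5-hydroxy-7-methoxy-2,2-dimethyl-2H-chromen-6-yl)-3-(methoxymethoxy)-3-phenylpropan-1-one
Product: 19 (S)-3-hydroxy-1-(5-hydroxy-7-methoxy-2,2-dimethyl-2H-chromen-6-yl)-3-phenylpropan-1-one
Conditions: HCl (cat.), MeOH, rt
Reagents that add atoms: none
Why: Acid-catalysed acetal exchange with methanol cleaves the methoxymethyl ether at the acetal carbon and not at the benzylic C3'–O bond, so the (S) configuration is untouched; dilute acid at room temperature should be too weak to dehydrate the hydrogen-bonded β-hydroxy ketone or to add methanol to the chromene.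

## Compound list

1 | phloroglucinol (benzene-1,3,5-triol) | Oc1cc(O)cc(O)c1 | starting material
2 | 3-methylbut-2-enoic acid | CC(C)=CC(=O)O | starting material
3 | 5,7-dihydroxy-2,2-dimethylchroman-4-one | CC1(C)CC(=O)c2c(O)cc(O)cc2O1 | intermediate
4 | 5-hydroxy-7-methoxy-2,2-dimethylchroman-4-one | COc1cc(O)c2C(=O)CC(C)(C)Oc2c1 | intermediate
5 | (±)-7-methoxy-2,2-dimethylchromane-4,5-diol | COc1cc(O)c2C(O)CC(C)(C)Oc2c1 | intermediate
6 | 7-methoxy-2,2-dimethyl-2H-chromen-5-ol | COc1cc(O)c2C=CC(C)(C)Oc2c1 | intermediate
7 | 7-methoxy-2,2-dimethyl-2H-chromen-5-yl N-isopropylcarbamate | COc1cc(OC(=O)NC(C)C)c2C=CC(C)(C)Oc2c1 | intermediate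
8 | 7-methoxy-2,2-dimethyl-2H-chromen-5-yl N-(tert-butyldimethylsilyl)-N-isopropylcarbamate | COc1cc(OC(=O)N(C(C)C)[Si](C)(C)C(C)(C)C)c2C=CC(C)(C)Oc2c1 | intermediate
9 | [5-{[N-(tert-butyldimethylsilyl)-N-isopropylcarbamoyl]oxy}-7-methoxy-2,2-dimethyl-2H-chromen-6-yl]lithium | COc1c([Li])c(OC(=O)N(C(C)C)[Si](C)(C)C(C)(C)C)c2C=CC(C)(C)Oc2c1 | intermediate
10 | 7-methoxy-2,2-dimethyl-6-(trimethylsilyl)-2H-chromen-5-yl N-(tert-butyldimethylsilyl)-N-isopropylcarbamate | COc1c([Si](C)(C)C)c(OC(=O)N(C(C)C)[Si](C)(C)C(C)(C)C)c2C=CC(C)(C)Oc2c1 | intermediate
11 | 7-methoxy-2,2-dimethyl-6-(trimethylsilyl)-2H-chromen-5-yl N-isopropylcarbamate | COc1c([Si](C)(C)C)c(OC(=O)NC(C)C)c2C=CC(C)(C)Oc2c1 | intermediate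
12 | 7-methoxy-2,2-dimethyl-6-(trimethylsilyl)-2H-chromen-5-ol | COc1c([Si](C)(C)C)c(O)c2C=CC(C)(C)Oc2c1 | intermediate
13 | 7-methoxy-2,2-dimethyl-6-(trimethylsilyl)-2H-chromen-5-yl trifluoromethanesulfonate | COc1cc2c(c(OS(=O)(=O)C(F)(F)F)c1[Si](C)(C)C)C=CC(C)(C)O2 | intermediate
14 | ethyl (S)-3-hydroxy-3-phenylpropanoate | CCOC(=O)C[C@H](O)c1ccccc1 | starting material
15 | ethyl (S)-3-(methoxymethoxy)-3-phenylpropanoate | CCOC(=O)C[C@H](OCOC)c1ccccc1 | intermediate
16 | (S)-3-(methoxymethoxy)-3-phenylpropanoic acid | OC(=O)C[C@H](OCOC)c1ccccc1 | intermediate
17 | 7-methoxy-2,2-dimethyl-5,6-didehydro-2H-chromene (5,6-aryne) | COC1=CC2=C(C#C1)C=CC(C)(C)O2 | intermediate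
18 | (S)-1-(5-hydroxy-7-methoxy-2,2-dimethyl-2H-chromen-6-yl)-3-(methoxymethoxy)-3-phenylpropan-1-one | COc1cc2c(c(O)c1C(=O)C[C@H](OCOC)c1ccccc1)C=CC(C)(C)O2 | intermediate
19 | (S)-3-hydroxy-1-(5-hydroxy-7-methoxy-2,2-dimethyl-2H-chromen-6-yl)-3-phenylpropan-1-one | COc1cc2c(c(O)c1C(=O)C[C@H](O)c1ccccc1)C=CC(C)(C)O2 | target

## Step count and risks

Total: 10 steps. Longest linear sequence: 8 steps (steps 1 to 6, 9 and 10); the acid branch (steps 7 and 8) joins at step 9.

**Step 9 (key step).** Three processes could spoil it:
- protonation of the C6 aryl anion by the hydrogen fluoride formed from the acid before acyl transfer, so that only O-arylation occurs;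
- base-induced β-elimination of the methoxymethoxy group from the product ketone at 125 °C, followed by conjugate addition of the C5 phenoxide, with loss of C3';
- erosion of regioselectivity, because C5 is also flanked by the ring-fused C4a.

The fallback replaces the aryne by directed metalation and acylation. It sets out from 6 and 16 and returns at 19. Chromenol 6 would be protected with MOMCl and i-Pr2NEt as 7-methoxy-5-(methoxymethoxy)-2,2-dimethyl-2H-chromene F1. Acid 16 would be coupled with N,O-dimethylhydroxylamine hydrochloride and a carbodiimide to (S)-N-methoxy-3-(methoxymethoxy)-N-methyl-3-phenylpropanamide F2. Lithiation of F1 with n-BuLi in THF at 0 °C should occur at C6, between the acetal oxygen and the methoxyl. Addition to F2 at −78 °C should give (S)-1-[7-methoxy-5-(methoxymethoxy)-2,2-dimethyl-2H-chromen-6-yl]-3-(methoxymethoxy)-3-phenylpropan-1-one F3. HCl in methanol would then remove both acetals to give 19.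

**Step 5.** The organolithium may deprotonate C8 (between the two ether oxygens), add across the C3=C4 styrene bond, or let the carbamoyl group migrate to C6 on warming before the quench. The fallback avoids deprotonation altogether and uses halogen–metal exchange. It sets out from 6 and returns at 13. Amine-mediated ortho-bromination (NBS, catalytic i-Pr2NH, CH2Cl2, −78 to 0 °C) should give 6-bromo-7-methoxy-2,2-dimethyl-2H-chromen-5-ol F4, C6 being the only free ortho position. Silylation with (Me3Si)2NH would give [(6-bromo-7-methoxy-2,2-dimethyl-2H-chromen-5-yl)oxy]trimethylsilane F5. Bromine–lithium exchange with n-BuLi at −78 °C, followed by migration of silicon from oxygen to carbon (retro-Brook rearrangement), gives the lithium salt of 12, which Tf2O converts into 13.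

**Step 3.** The ortho-hydroxybenzylic alkoxide may lose oxide to a quinone methide that takes up a second hydride (over-reduction to the chroman), the chelated ketone may reduce incompletely, and the acid used for dehydration may dimerise the electron-rich chromene. The fallback masks the phenol so that no quinone methide can form. It sets out from 4 and returns at 6. TBSCl and imidazole in DMF would give 5-(tert-butyldimethylsilyloxy)-7-methoxy-2,2-dimethylchroman-4-one F6. NaBH4 in methanol would give racemic 5-(tert-butyldimethylsilyloxy)-7-methoxy-2,2-dimethylchroman-4-ol F7. Catalytic p-TsOH in toluene would dehydrate it to tert-butyl[(7-methoxy-2,2-dimethyl-2H-chromen-5-yl)oxy]dimethylsilane F8, and Bu4NF in THF would release 6.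

**Step 10.** Acid may dehydrate the β-hydroxy ketone to the chalcone, which cyclises onto the C5 hydroxyl, or may add methanol to the chromene double bond. Conditions mild enough to avoid both may leave the acetal partly intact. The fallback changes the protecting group to one removed oxidatively at neutral pH. It sets out from 14 and returns at 19. 4-Methoxybenzyl trichloroacetimidate and catalytic camphorsulfonic acid would give ethyl (S)-3-[(4-methoxybenzyl)oxy]-3-phenylpropanoate F9. LiOH would give (S)-3-[(4-methoxybenzyl)oxy]-3-phenylpropanoic acid F10. Aryne insertion with 13 under the conditions of step 9 would give (S)-1-(5-hydroxy-7-methoxy-2,2-dimethyl-2H-chromen-6-yl)-3-[(4-methoxybenzyl)oxy]-3-phenylpropan-1-one F11. DDQ in CH2Cl2 with pH 7 buffer at 0 °C would release 19.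

## Further compounds

F1 | step 9 | 7-methoxy-5-(methoxymethoxy)-2,2-dimethyl-2H-chromene | COCOc1cc(OC)cc2c1C=CC(C)(C)O2
F2 | step 9 | (S)-N-methoxy-3-(methoxymethoxy)-N-methyl-3-phenylpropanamide | CON(C)C(=O)C[C@H](OCOC)c1ccccc1
F3 | step 9 | (S)-1-[7-methoxy-5-(methoxymethoxy)-2,2-dimethyl-2H-chromen-6-yl]-3-(methoxymethoxy)-3-phenylpropan-1-one | COCOc1c(C(=O)C[C@H](OCOC)c2ccccc2)c(OC)cc2c1C=CC(C)(C)O2
F4 | step 5 | 6-bromo-7-methoxy-2,2-dimethyl-2H-chromen-5-ol | COc1c(Br)c(O)c2C=CC(C)(C)Oc2c1
F5 | step 5 | [(6-bromo-7-methoxy-2,2-dimethyl-2H-chromen-5-yl)oxy]trimethylsilane | COc1c(Br)c(O[Si](C)(C)C)c2C=CC(C)(C)Oc2c1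
F6 | step 3 | 5-(tert-butyldimethylsilyloxy)-7-methoxy-2,2-dimethylchroman-4-one | COc1cc(O[Si](C)(C)C(C)(C)C)c2C(=O)CC(C)(C)Oc2c1
F7 | step 3 | (±)-5-(tert-butyldimethylsilyloxy)-7-methoxy-2,2-dimethylchroman-4-ol | COc1cc(O[Si](C)(C)C(C)(C)C)c2C(O)CC(C)(C)Oc2c1
F8 | step 3 | tert-butyl[(7-methoxy-2,2-dimethyl-2H-chromen-5-yl)oxy]dimethylsilane | COc1cc(O[Si](C)(C)C(C)(C)C)c2C=CC(C)(C)Oc2c1
F9 | step 10 | ethyl (S)-3-[(4-methoxybenzyl)oxy]-3-phenylpropanoate | CCOC(=O)C[C@H](OCc1ccc(OC)cc1)c1ccccc1
F10 | step 10 | (S)-3-[(4-methoxybenzyl)oxy]-3-phenylpropanoic acid | OC(=O)C[C@H](OCc1ccc(OC)cc1)c1ccccc1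
F11 | step 10 | (S)-1-(5-hydroxy-7-methoxy-2,2-dimethyl-2H-chromen-6-yl)-3-[(4-methoxybenzyl)oxy]-3-phenylpropan-1-one | COc1cc2c(c(O)c1C(=O)C[C@H](OCc1ccc(OC)cc1)c1ccccc1)C=CC(C)(C)O2
A1 | alternative 1 | 7-methoxy-5-(methoxymethoxy)-2,2-dimethyl-2H-chromene | COCOc1cc(OC)cc2c1C=CC(C)(C)O2
A2 | alternative 1 | 5-methoxy-3-(methoxymethoxy)-2-(trimethylsilyl)phenyl trifluoromethanesulfonate | COCOc1cc(OC)cc(OS(=O)(=O)C(F)(F)F)c1[Si](C)(C)C
A3 | alternative 1 | 3-methylbut-2-enal | CC(C)=CC=O
A4 | alternative 1 | 5-methoxyresorcinol | COc1cc(O)cc(O)c1
A5 | alternative 2 | (S)-3-(tert-butyldimethylsilyloxy)-1-(5-hydroxy-7-methoxy-2,2-dimethyl-2H-chromen-6-yl)-3-phenylpropan-1-one | COc1cc2c(c(O)c1C(=O)C[C@H](O[Si](C)(C)C(C)(C)C)c1ccccc1)C=CC(C)(C)O2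
A6 | alternative 2 | 5-[methoxy(trimethylsilyloxy)methylidene]-2,2-dimethyl-6-methylidene-5,6-dihydro-2H-pyran | COC(O[Si](C)(C)C)=C1C=CC(C)(C)OC1=C
A7 | alternative 2 | (S)-5-(tert-butyldimethylsilyloxy)-1-methoxy-5-phenylpent-1-yn-3-one | COC#CC(=O)C[C@H](O[Si](C)(C)C(C)(C)C)c1ccccc1
A8 | alternative 3 | 5-hydroxy-7-methoxy-2H-chromen-2-one | COc1cc(O)c2C=CC(=O)Oc2c1
A9 | alternative 3 | 7-methoxy-2,2-dimethyl-2H-chromen-5-ol | COc1cc(O)c2C=CC(C)(C)Oc2c1
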